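**Plan**

Numbering: ten-membered carbocycle C1–C10 (C1=C10 enoate with ester C14 on C10, exo-methylene C4=C15, carbinol C5, lactone oxygen on C6, lactone carbons C11(=C13)–C12 on C7, angelate on C8).
Cuts: first C4–C5 in the carbocycle, because the allylic carbinol C5 beside the exo-methylene carbon C4 is the adduct of a 2-metalated 1-alkene and an aldehyde; then the lactone O6–C12 bond and the angelate ester, the C7–C8 bond (2-carboxyallyl metal plus aldehyde), the C8 aldehyde (from a vinyl group) and C1=C10 (Wittig).
Forward: the iodoalkene chain C1–C4 is joined to an allyl-bearing ylide (C1=C10), the allyl group is cut to the C8 aldehyde, an indium allylation with a glyceraldehyde-derived (Z)-2-(bromomethyl)alkenoate makes C7–C8, O8 is angeloylated, acid closes the five-membered 6,12-lactone (first ring), C5 is oxidised to the aldehyde, and the ten-membered ring closes last.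
Stereochemistry: C6 from (R)-glyceraldehyde acetonide; C7 and C8 from the allylation (attack anti to the dioxolane C–O bond; the (Z)-allylindium chair gives the syn C7/C8 pair); C5 from the chiral ligand on chromium in the ring closure; C1=C10 (E) from the stabilised ylide; the angelate (Z) from angelic acid.

Key step: step 12

Assumption: (R)-glyceraldehyde acetonide is taken as a purchasable chiral-pool aldehyde (also available in one operation from 1,2:5,6-di-O-isopropylidene-D-mannitol and NaIO4) and is used freshly distilled.

**Route**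

Step 1
Reactants: 1 pent-4-yn-1-ol
Product: 2 4-iodopent-4-en-1-ol
Conditions: NaI, Me3SiCl, H2O, MeCN, rt
Reagents that add atoms: sodium iodide, [Na+].[I-]
Why: Hydrogen iodide made in the flask adds to the terminal alkyne in the Markovnikov sense (alkyne hydroiodination), which should give the 2-iodo-1-alkene that later becomes the C4 nucleophile.

Step 2
Reactants: 2 4-iodopent-4-en-1-ol
Product: 3 4-iodopent-4-enal
Conditions: Dess–Martin periodinane, CH2Cl2, 0 °C to rt
Reagents that add atoms: none
Why: Dess–Martin oxidation takes the primary alcohol to the aldehyde under neutral conditions that leave the alkenyl iodide alone.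

Step 3
Reactants: 4 methyl 2-(triphenyl-λ5-phosphanylidene)acetate (2 equiv); 5 allyl bromide
Product: 7 methyl 2-(triphenyl-λ5-phosphanylidene)pent-4-enoate, via phosphonium bromide 6 (not isolated)
Conditions: EtOAc, reflux; filtration of the precipitated salt
Reagents that add atoms: none
Why: C-alkylation of the ester-stabilised ylide by the reactive allylic bromide is followed by transylidation, the second equivalent of 4 deprotonating salt 6 and leaving as its insoluble hydrobromide.

Step 4
Reactants: 7 methyl 2-(triphenyl-λ5-phosphanylidene)pent-4-enoate; 3 4-iodopent-4-enal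
Product: 8 methyl (2E)-6-iodo-2-(prop-2-en-1-yl)hepta-2,6-dienoate
Conditions: CH2Cl2, 40 °C
Reagents that add atoms: none
Why: A Wittig reaction of an α-substituted ester-stabilised ylide with an unbranched aldehyde reliably places the ester trans to the new chain, which is the C1=C10 geometry of the target, and no base is present that could harm the aldehyde.

Step 5
Reactants: 8 methyl (2E)-6-iodo-2-(prop-2-en-1-yl)hepta-2,6-dienoate
Product: 10 methyl (2E)-6-iodo-2-(2-oxoethyl)hepta-2,6-dienoate, via diol 9 (not isolated)
Conditions: OsO4 (2 mol%), NaIO4, 2,6-lutidine, dioxane/H2O 3:1, 0 °C to rt; used crude at once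
Reagents that add atoms: osmium tetroxide, O=[Os](=O)(=O)=O; sodium periodate, [Na+].[O-]I(=O)(=O)=O
Why: In this Lemieux–Johnson cleavage OsO4 should dihydroxylate the electron-rich monosubstituted alkene well ahead of the ester-conjugated trisubstituted alkene and the iodine-deactivated 1,1-disubstituted alkene, periodate cutting diol 9 as it forms, and the β,γ-unsaturated aldehyde is not stored because it can slip into conjugation.

Step 6
Reactants: 11 (4R)-2,2-dimethyl-1,3-dioxolane-4-carbaldehyde; 12 tert-butyl prop-2-enoate
Product: 13 tert-butyl 2-{[(4R)-2,2-dimethyl-1,3-dioxolan-4-yl](hydroxy)methyl}prop-2-enoate (mixture of carbinol epimers)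
Conditions: DABCO, 1,4-dioxane/H2O 1:1, rt
Reagents that add atoms: none
Why: In this Morita–Baylis–Hillman reaction the amine-acrylate zwitterion adds to the reactive α-alkoxy aldehyde; the new carbinol becomes sp2 in step 7, so only the dioxolane centre (later C6), taken from the chiral pool, matters.

Step 7
Reactants: 13 tert-butyl 2-{[(4R)-2,2-dimethyl-1,3-dioxolan-4-yl](hydroxy)methyl}prop-2-enoate
Product: 14 tert-butyl (2Z)-2-(bromomethyl)-3-[(4S)-2,2-dimethyl-1,3-dioxolan-4-yl]prop-2-enoate
Conditions: N-bromosuccinimide, Me2S, CH2Cl2, 0 °C to rt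
Reagents that add atoms: N-bromosuccinimide, O=C1CCC(=O)N1Br
Why: Corey–Kim-type activation of the allylic alcohol and SN2′ entry of bromide give the rearranged primary allylic bromide, which for ester-derived adducts of this kind forms with the (Z) geometry (dioxolanyl cis to CH2Br) under acid-free conditions that spare the acetonide.

Step 8
Reactants: 14 tert-butyl (2Z)-2-(bromomethyl)-3-[(4S)-2,2-dimethyl-1,3-dioxolan-4-yl]prop-2-enoate; 10 methyl (2E)-6-iodo-2-(2-oxoethyl)hepta-2,6-dienoate
Product: 16 1-tert-butyl 7-methyl (3R,4R,6E)-3-[(4S)-2,2-dimethyl-1,3-dioxolan-4-yl]-4-hydroxy-6-(4-iodopent-4-en-1-ylidene)-2-methylideneheptanedioate, via allylindium dibromide 15 (not isolated)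
Conditions: indium powder, THF/H2O 1:1, rt
Reagents that add atoms: none
Why: In this indium-mediated Barbier allylation (SE2′ through a closed six-membered chair) the (Z) geometry of 15 with the aldehyde chain equatorial should give the syn C7/C8 pair (O8 and C6 syn along C9–C8–C7–C11), while allylic 1,3-strain holds the dioxolane C6–H in the alkene plane so that the aldehyde adds anti to the C6–O bond and sets C7 relative to C6, and the neutral aqueous medium spares the enoate, the alkenyl iodide and the tert-butyl ester, which does not lactonise onto O8.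

Step 9
Reactants: 16 hydroxy diester (as named in step 8); 17 angelic acid
Product: 18 1-tert-butyl 7-methyl (3R,4R,6E)-3-[(4S)-2,2-dimethyl-1,3-dioxolan-4-yl]-6-(4-iodopent-4-en-1-ylidene)-2-methylidene-4-{[(2Z)-2-methylbut-2-enoyl]oxy}heptanedioate
Conditions: 2,4,6-Cl3C6H2COCl, Et3N, toluene, rt; then 16, 80 °C
Reagents that add atoms: none
Why: Yamaguchi-type acylation through the preformed angelic 2,4,6-trichlorobenzoic mixed anhydride without a nucleophilic catalyst is the established way to put an angelate on a hindered secondary alcohol without (Z) to (E) isomerisation.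

Step 10
Reactants: 18 angelate diester (as named in step 9)
Product: 20 methyl (2E)-2-{(2R)-2-[(2S,3R)-2-(hydroxymethyl)-4-methylidene-5-oxooxolan-3-yl]-2-{[(2Z)-2-methylbut-2-enoyl]oxy}ethyl}-6-iodohepta-2,6-dienoate, via dihydroxy acid 19 (not isolated)
Conditions: CF3CO2H/H2O 9:1, 0 °C to rt; evaporation with toluene
Reagents that add atoms: none
Why: Acidolysis removes the acetonide and the tert-butyl ester in one operation and the freed γ-hydroxy acid 19 should lactonise (Fischer-type) onto O6 to the five-membered ring in preference to the six-membered alternative through O5, which leaves the C5 alcohol free and the C6 and C7 substituents trans on the lactone.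

Step 11
Reactants: 20 lactone alcohol (as named in step 10)
Product: 21 methyl (2E)-2-{(2R)-2-[(2S,3R)-2-formyl-4-methylidene-5-oxooxolan-3-yl]-2-{[(2Z)-2-methylbut-2-enoyl]oxy}ethyl}-6-iodohepta-2,6-dienoate
Conditions: Dess–Martin periodinane, CH2Cl2, 0 °C to rt; used directly
Reagents that add atoms: none
Why: Dess–Martin oxidation under neutral non-aqueous conditions should give the α-acyloxy aldehyde without epimerising C6 or touching the Michael acceptors.

Step 12
Reactants: 21 seco iodo aldehyde (as named in step 11)
Product: 22 CNP0163095.1, the (5S,6S,7R,8R)-8-angeloyloxy-5-hydroxy-1(10)E,4(15),11(13)-germacratrien-6,12-olide 14-methyl ester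
Conditions: CrCl2 (20 mol%), NiCl2(MeOCH2CH2OMe) (2 mol%), chiral 2-(2-sulfonamidophenyl)oxazoline ligand (antipode for Si-face delivery at C5), (C5H5)2ZrCl2 (1.1 equiv), Bu4NBr, DMF, Al anode, Ni-foam cathode, constant current, rt, slow addition of 21 to about 2 mM; aqueous work-up
Reagents that add atoms: none
Why: Zerovalent nickel inserts into the C4–I bond, the alkenyl group passes to trivalent chromium and adds to the C5 aldehyde, (C5H5)2ZrCl2 takes the alkoxide off chromium, and the cathode returns trivalent chromium to the divalent state while the aluminium anode is consumed. The closest known reaction is the Ni/Cr-mediated Nozaki–Hiyama–Kishi macrocyclisation of iodoalkenyl aldehydes, run here with catalytic chromium under electroreductive turnover. The ten-membered carbocycle closes by a 10-exo-trig addition, helped by slow addition into dilute solution and by the turn that the cis-disposed C9 and C2 on the C1=C10 enoate and the trans-lactone put into the chain. The new C5 centre is set by the chiral sulfonamide ligand on chromium, which must deliver C4 to the Si face of the aldehyde; the open-chain polar 1,2-induction model (nucleophile anti to the C6–O bond) points to the 5,6-anti epimer, whereas the target is 5,6-syn, so the ligand antipode is chosen to override the substrate. Chemoselectivity rests on the alkenylchromium reagent, which adds to aldehydes but not to the two enoates, the angelate or the α-methylene lactone, and on a cathode potential held at the chromium couple, below what would reduce the aldehyde or the conjugated esters.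

**Compound list**

1 | pent-4-yn-1-ol | C#CCCCO | starting material
2 | 4-iodopent-4-en-1-ol | C=C(I)CCCO | intermediate
3 | 4-iodopent-4-enal | C=C(I)CCC=O | intermediate
4 | methyl 2-(triphenyl-λ5-phosphanylidene)acetate | COC(=O)C=P(c1ccccc1)(c1ccccc1)c1ccccc1 | starting material
5 | allyl bromide (3-bromoprop-1-ene) | C=CCBr | starting material
6 | (1-methoxy-1-oxopent-4-en-2-yl)triphenylphosphonium bromide | C=CCC(C(=O)OC)[P+](c1ccccc1)(c1ccccc1)c1ccccc1.[Br-] | intermediate
7 | methyl 2-(triphenyl-λ5-phosphanylidene)pent-4-enoate | C=CCC(C(=O)OC)=P(c1ccccc1)(c1ccccc1)c1ccccc1 | intermediate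
8 | methyl (2E)-6-iodo-2-(prop-2-en-1-yl)hepta-2,6-dienoate | C=CC/C(C(=O)OC)=C\CCC(I)=C | intermediate
9 | methyl (2E)-2-(2,3-dihydroxypropyl)-6-iodohepta-2,6-dienoate (racemic at the carbinol) | OCC(O)C/C(C(=O)OC)=C\CCC(I)=C | intermediate
10 | methyl (2E)-6-iodo-2-(2-oxoethyl)hepta-2,6-dienoate | O=CC/C(C(=O)OC)=C\CCC(I)=C | intermediate
11 | (4R)-2,2-dimethyl-1,3-dioxolane-4-carbaldehyde ((R)-glyceraldehyde acetonide) | O=C[C@H]1COC(C)(C)O1 | starting material
12 | tert-butyl prop-2-enoate | C=CC(=O)OC(C)(C)C | starting material
13 | tert-butyl 2-{[(4R)-2,2-dimethyl-1,3-dioxolan-4-yl](hydroxy)methyl}prop-2-enoate (carbinol epimers) | C=C(C(=O)OC(C)(C)C)C(O)[C@H]1COC(C)(C)O1 | intermediate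
14 | tert-butyl (2Z)-2-(bromomethyl)-3-[(4S)-2,2-dimethyl-1,3-dioxolan-4-yl]prop-2-enoate | BrC/C(C(=O)OC(C)(C)C)=C\[C@H]1COC(C)(C)O1 | intermediate
15 | allylindium reagent from 14, drawn as the allylindium dibromide | Br[In](Br)C/C(C(=O)OC(C)(C)C)=C\[C@H]1COC(C)(C)O1 | intermediate
16 | 1-tert-butyl 7-methyl (3R,4R,6E)-3-[(4S)-2,2-dimethyl-1,3-dioxolan-4-yl]-4-hydroxy-6-(4-iodopent-4-en-1-ylidene)-2-methylideneheptanedioate | C=C(C(=O)OC(C)(C)C)[C@@H]([C@H]1COC(C)(C)O1)[C@H](O)C/C(C(=O)OC)=C\CCC(I)=C | intermediate
17 | angelic acid, (2Z)-2-methylbut-2-enoic acid | C/C=C(/C)C(=O)O | starting material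
18 | 1-tert-butyl 7-methyl (3R,4R,6E)-3-[(4S)-2,2-dimethyl-1,3-dioxolan-4-yl]-6-(4-iodopent-4-en-1-ylidene)-2-methylidene-4-{[(2Z)-2-methylbut-2-enoyl]oxy}heptanedioate | C=C(C(=O)OC(C)(C)C)[C@@H]([C@H]1COC(C)(C)O1)[C@H](OC(=O)/C(C)=C\C)C/C(C(=O)OC)=C\CCC(I)=C | intermediate
19 | dihydroxy acid from 18 (acetonide and tert-butyl ester removed, free C5 and C6 hydroxyls and C12 acid, configurations unchanged) | C=C(C(=O)O)[C@@H]([C@H](O)CO)[C@H](OC(=O)/C(C)=C\C)C/C(C(=O)OC)=C\CCC(I)=C | intermediate
20 | methyl (2E)-2-{(2R)-2-[(2S,3R)-2-(hydroxymethyl)-4-methylidene-5-oxooxolan-3-yl]-2-{[(2Z)-2-methylbut-2-enoyl]oxy}ethyl}-6-iodohepta-2,6-dienoate | C=C1C(=O)O[C@H](CO)[C@H]1[C@H](OC(=O)/C(C)=C\C)C/C(C(=O)OC)=C\CCC(I)=C | intermediate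
21 | methyl (2E)-2-{(2R)-2-[(2S,3R)-2-formyl-4-methylidene-5-oxooxolan-3-yl]-2-{[(2Z)-2-methylbut-2-enoyl]oxy}ethyl}-6-iodohepta-2,6-dienoate (seco iodo aldehyde) | C=C1C(=O)O[C@H](C=O)[C@H]1[C@H](OC(=O)/C(C)=C\C)C/C(C(=O)OC)=C\CCC(I)=C | intermediate
22 | CNP0163095.1, (5S,6S,7R,8R)-8-angeloyloxy-5-hydroxy-1(10)E,4(15),11(13)-germacratrien-6,12-olide 14-methyl ester | C=C1C(=O)O[C@H]2[C@H]1[C@H](OC(=O)/C(C)=C\C)C/C(C(=O)OC)=C\CCC(=C)[C@@H]2O | target

**Step count**

Total: 12 steps. Longest linear sequence: 9 steps (1 → 2 → 3 → 8 → 10 → 16 → 18 → 20 → 21 → 22; steps 1, 2, 4, 5, 8, 9, 10, 11, 12).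

**Steps most likely to fail**

Step 12. Oligomerisation may outrun ring closure, and addition may go to the Re face of the aldehyde because the C6–O bond biases the open chain toward the 5,6-anti epimer.

Step 8. Facial selectivity at C7 relative to the dioxolane centre may be poor, since the equatorial aldehyde chain sits close to the dioxolane in the (Z)-type chair, and aldehyde 10 may isomerise into conjugation before it is captured. The fallback sets out from 13 and returns at 20, and lets the lactone ring fix the face instead of the open-chain dioxolane. CF3CO2H/H2O on 13 removes both protecting groups and closes the lactone to the hydroxy lactone (5R)-4-hydroxy-5-(hydroxymethyl)-3-methylideneoxolan-2-one F1. The primary alcohol is silylated (tert-butyldiphenylsilyl chloride, imidazole) to the silyl ether F2. PBr3 in Et2O at 0 °C gives, with allylic transposition, the cyclic bromide (5S)-3-(bromomethyl)-5-{[(tert-butyldiphenylsilyl)oxy]methyl}furan-2(5H)-one F3. Indium-mediated Barbier reaction of F3 with 10 should add the aldehyde to C7 trans to the C6 substituent; because this reagent is locked in the (E)-type geometry, the chair should give the C8-epimeric hydroxy lactone F4. Mitsunobu esterification of F4 with angelic acid 17 (PPh3, diisopropyl azodicarboxylate) inverts C8 and gives the angelate silyl ether F5. HF·pyridine then frees the C5 alcohol and gives 20.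

Step 9. Transfer of the hindered angeloyl group at 80 °C may be slower than lactonisation of O8 onto the C14 methyl ester, or the angelate may isomerise from (Z) to (E). The fallback sets out from 16 and returns at 18, and builds the angelate on the oxygen instead of transferring it. The alcohol is acylated at 0 °C with the small, reactive 2-[bis(2,2,2-trifluoroethoxy)phosphoryl]propanoic acid (carbodiimide, catalytic 4-dimethylaminopyridine) to the phosphonate ester F6. Still–Gennari olefination of F6 with acetaldehyde (KN(SiMe3)2, 18-crown-6, THF, −78 °C) should then give the (Z)-2-methylbut-2-enoate 18.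

**Further compounds**

F1 | step 8 | (5R)-4-hydroxy-5-(hydroxymethyl)-3-methylideneoxolan-2-one (C4 epimers) | C=C1C(=O)O[C@H](CO)C1O
F2 | step 8 | (5R)-5-{[(tert-butyldiphenylsilyl)oxy]methyl}-4-hydroxy-3-methylideneoxolan-2-one (C4 epimers) | C=C1C(=O)O[C@H](CO[Si](c2ccccc2)(c2ccccc2)C(C)(C)C)C1O
F3 | step 8 | (5S)-3-(bromomethyl)-5-{[(tert-butyldiphenylsilyl)oxy]methyl}furan-2(5H)-one | O=C1O[C@H](CO[Si](c2ccccc2)(c2ccccc2)C(C)(C)C)C=C1CBr
F4 | step 8 | C8-epimeric hydroxy lactone silyl ether (6S,7R,8S; free 8-OH, trans-lactone, C5 silyl ether) | C=C1C(=O)O[C@H](CO[Si](c2ccccc2)(c2ccccc2)C(C)(C)C)[C@H]1[C@@H](O)C/C(C(=O)OC)=C\CCC(I)=C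
F5 | step 8 | tert-butyldiphenylsilyl ether of 20 (6S,7R,8R angelate) | C=C1C(=O)O[C@H](CO[Si](c2ccccc2)(c2ccccc2)C(C)(C)C)[C@H]1[C@H](OC(=O)/C(C)=C\C)C/C(C(=O)OC)=C\CCC(I)=C
F6 | step 9 | 2-[bis(2,2,2-trifluoroethoxy)phosphoryl]propanoate of 16 (epimers at the phosphonate carbon) | C=C(C(=O)OC(C)(C)C)[C@@H]([C@H]1COC(C)(C)O1)[C@H](OC(=O)C(C)P(=O)(OCC(F)(F)F)OCC(F)(F)F)C/C(C(=O)OC)=C\CCC(I)=C
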